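## Structural features

The target is a tetracyclic C20 diterpenoid monoacetate. It has a trans-fused decalin of the labdane type (ring A: C1–C5, C10; ring B: C5–C10; 5α-H, 10β-CH3), a cyclobutane (C8, C9, C14, C15) cis-fused to ring B across C8–C9 on the α face, and a cyclopentane (ring D: C9, C11, C12, C13, C14) fused to the cyclobutane across C9–C14, so C9 belongs to three rings. There are seven stereocentres (C5, C6, C8, C9, C10, C13, C14). C8, C9 and C10 are contiguous quaternary carbons, and the tertiary carbinol C13 stands next to the ring-fusion methine C14 with its hydroxyl cis to H-14 and trans to the cyclobutane methylene C15. Ring B carries the C7 ketone between quaternary C8 and C6, whose acetoxy group is β, on the face crowded by the C4β, C8β and C10β methyl groups. The fragile parts are the α-acetoxy ketone (epimerisation at C6, acyl migration, reductive loss of acetate), the tertiary alcohol (elimination) and the four-membered ring attached to the C7 carbonyl carbon (ring opening when radical or anionic character develops at C7). The real difficulty is the vicinal quaternary pair C8/C9 inside the cyclobutane next to quaternary C10, together with the relative configuration at C13 and the axial C6 acetate. The key step exploits the fact that C13 is bonded to cyclobutane carbon C14 and is reachable from C9 through C11–C12: a C13 ketyl on a 3-oxobutyl chain can add 5-exo to C14 of a C14=C15 cyclobutene, which closes ring D, forces the cis C9–C14 fusion and places the oxygen anti to C15.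

## Logic of the disconnections

16 to 15: the C5–H and C6–H bonds are cut (retro-hydrogenation). An axial 6β-acetate cannot be delivered by an electrophile, which would come from the open α face, but it results if two hydrogens come from that face. The gain is the loss of two stereocentres. The demand is syn addition to a tetrasubstituted alkene from the α face only.

15 to 12 (through 14 and 13): the acetyl C–O bond and then the C6–O bond are cut. C8 is quaternary, so C6 is the only enolisable position of the C7 ketone and enolate autoxidation is regiochemically unambiguous. The gain is an unfunctionalised C6. The demand is that oxidation stops at the enolised α-diketone.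

12 to 11: no skeletal bond is cut; the C7 carbonyl is taken back to a carbinol. A C7 ketone would compete for the reductant in the ring D closure and its ketyl would open the four-membered ring. The demand is oxidation of a hindered secondary alcohol beside a tertiary one.

11 to 10: C13–C14 is cut, which opens ring D and removes the C13 and C14 stereocentres. The precursor has only five stereocentres and a free methyl ketone. The demand is a ketyl addition that is 5-exo, cis-fusing and anti-selective at C13.

10 to 8 (through 9): only C–O bonds change: the C13 ketone becomes its dioxolane and the C7 carbinol becomes the ketone. This allows a photochemically active enone at C7 while the side-chain carbonyl is masked during C7 reduction. The demand is a reduction and a mild acetal cleavage that leave the cyclobutene intact.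

8 to 6 and 7: C8–C15 and C9–C14 are cut (retro-[2+2]). Both quaternary stereocentres and the four-membered ring disappear in one operation, leaving a flat enone and a two-carbon gas. The demand is addition on the α face and survival of the β,γ-unsaturated ketone product under irradiation.

6 to 4 (through 5): the C7 carbonyl oxygen and the dioxolane are removed. The gain is a simple tetrasubstituted alkene ketone. The demand is allylic oxidation at C7 in preference to C11 and C17.

4 to 1 (through 3 and 2): water is added back across C8=C9 (C8–O bond) and C14–C15 are reattached at C13 (C13–C14 bond). This reaches a cheap chiral-pool diol that already holds C5 and C10. The demands are selective cleavage of the vinyl carbinol and dehydration toward the tetrasubstituted alkene.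

## Other disconnections considered

Alternative 1: The cut is C7–C8 and C9–C10 of ring B, which divides the skeleton into the achiral silyloxy diene A2 and the achiral cyclobutenone A3. In the forward direction an endo [4+2] cycloaddition under a chiral Lewis acid would give adduct A1, which contains ring B, the C8/C9/C10 quaternary triad, the C7 oxygen and the four-membered ring as a cyclobutanone.

- In its favour: it is convergent, the absolute configuration would come from a catalyst, so either enantiomer and ring A analogues would be open, and the Δ5 alkene and C7 oxygen are useful handles for the ring B oxidation pattern.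
- Against it here: the diene terminus C10 is fully substituted with its methyl on the inside of the s-cis diene, and the C4 gem-dimethyl group twists the diene. The dienophile is tetrasubstituted, and C9–C10 would join two quaternary carbons. After A1, ring D would still have to be closed (aldol of C14 onto the unmasked C13 ketone, with no built-in preference for the required C13 configuration), and the C15 carbonyl would have to be removed from a β-hydroxy cyclobutanone prone to retro-aldol opening.
- Comparison: on structure it matches the chosen photocycloaddition in ambition and is better in convergence and in independence from the chiral pool. On mechanism it is concerted and catalyst-controlled but sterically at its limit, whereas the stepwise photochemical addition tolerates tetrasubstitution. On step economy, fragment preparation plus ring D closure, C15 deoxygenation and C6 adjustment should exceed the eleven steps of the chosen route.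

Alternative 2: The cut is C8–C15, with the cyclobutane seen as a contracted cyclopentanone. Photolysis of the α-diazo ketone A5 in methanol would trigger a Wolff rearrangement with migration of C8 and give ester A4.

- In its favour: the strain is introduced last from an unstrained precursor, migration proceeds with retention at C8, and the C13 carbinol is already set and protected. No cyclobutene has to survive reductions, and on this point the alternative is better than the chosen plan.
- Against it here: A5 holds the whole skeleton plus one carbon, so the C8/C9 quaternary pair is only moved into a hydrindanone and not simplified. Diazo transfer would have to distinguish C15 from C6, and the C7/C8/extra-carbonyl array is a non-enolisable 1,3-diketone open to retro-Claisen cleavage by methanol. The C15 ester of A4 would then have to be hydrolysed next to quaternary C8 and removed by radical decarboxylation, which creates and deletes a stereocentre.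
- Comparison: on structure the chosen route gains more, since the photocycloaddition makes the ring and both quaternary centres at once. On mechanism the two are equal in reliability of the reaction type. On step economy the alternative is clearly longer.

Alternative 3: The cut is C4–C5 and C9–C10, with rings A and B formed in a radical cascade from the acyclic dienoyl bicyclic enone A7. Fe(acac)3 with PhSiH3 would place a hydrogen atom on the isopropenyl group, the C4 radical would close 6-endo onto C5, the C10 radical would add to C9 of the strained enone, and protonation at C14 would give diketone A6.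

- In its favour: two rings, two C–C bonds and four stereocentres (C5, C9, C10, C14) would arise in one step under control of C8 alone. It also avoids the acetal and C7 redox operations that the chosen route spends around the ketyl step. On bond-forming economy of the key step it is better than the chosen plan.
- Against it here: A7 contains a cyclobutene whose double bond is shared with a cyclopentenone, a very strained enone carrying a quaternary stereocentre, and its enantioselective preparation is an unsolved sub-problem. The metal hydride would have to choose the 1,1-disubstituted alkene over the trisubstituted alkene and the enone. The C10 tertiary radical would have to bond to a fully substituted β-carbon, so premature reduction is a likely diversion. In A6 the C13 methyl would have to be added late, and nucleophilic attack from the exo face of the bicyclo[3.2.0]heptanone would place the hydroxyl cis to C15, opposite to the target.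
- Comparison: on structure it is more ambitious. On mechanism the chosen route is safer, because the ketyl transition state itself sets the C13 configuration. On step economy the alternative would win only if A7 were short to make, which is doubtful.

Key step: step 7

Remark: the labdanediol of the absolute configuration used here is the natural, levorotatory compound, so it is named (−)-sclareol.
Remark: the C7 carbinol in 9, 10 and 11 is drawn 7β; this centre is removed in step 8, so the 7α epimer would converge on the same ketone.

## Route

Step 1
Reactants: 1 (−)-sclareol [(13R)-labd-14-ene-8α,13-diol]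
Product: 3 8α-hydroxy-14,15-dinorlabdan-13-one, via labdane-8α,13,14,15-tetraol 2 (not isolated)
Conditions: OsO4 (cat.), NaIO4 (3.5 equiv), THF/H2O, rt
Reagents that add atoms: none
Why: Lemieux–Johnson oxidation: OsO4 dihydroxylates the only alkene to tetraol 2 and NaIO4 cleaves both C14–C15 and C13–C14, so the C13 hydroxyl oxygen becomes the ketone oxygen; the C8 carbinol and the ring stereocentres are not touched.

Step 2
Reactants: 3 8α-hydroxy-14,15-dinorlabdan-13-one
Product: 4 14,15-dinorlabd-8-en-13-one
Conditions: PPh3, I2, CH2Cl2, rt
Reagents that add atoms: none
Why: Dehydration of a tertiary alcohol with the PPh3–I2 couple: the alkoxyphosphonium ion ionises at C8 and the HI formed equilibrates the alkenes toward the tetrasubstituted Δ8 isomer, which deliberately removes the C8 and C9 stereocentres; the methyl ketone is inert to the reagent.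

Step 3
Reactants: 4 14,15-dinorlabd-8-en-13-one
Product: 5 13,13-ethylenedioxy-14,15-dinorlabd-8-ene
Conditions: HOCH2CH2OH, PPTS (cat.), toluene, reflux (Dean–Stark)
Reagents that add atoms: ethylene glycol, OCCO
Why: Acid-catalysed acetalisation of an unhindered methyl ketone with removal of water; the tetrasubstituted alkene is already the thermodynamic isomer, so mild acid cannot move it.

Step 4
Reactants: 5 13,13-ethylenedioxy-14,15-dinorlabd-8-ene
Product: 6 13,13-ethylenedioxy-14,15-dinorlabd-8-en-7-one
Conditions: CrO3, 3,5-dimethylpyrazole, CH2Cl2, −20 °C
Reagents that add atoms: chromium trioxide, O=[Cr](=O)=O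
Why: Allylic C–H oxidation with the CrO3–3,5-dimethylpyrazole complex, which is compatible with dioxolanes; the ring methylene C7 is preferred over C11 (shielded by quaternary C10 and its methyl) and over the primary C17 methyl.

Step 5
Reactants: 6 13,13-ethylenedioxy-14,15-dinorlabd-8-en-7-one; 7 acetylene
Product: 8 13,13-ethylenedioxy-13,14-seco-8,15:9,14-dicyclolabd-14-en-7-one (cyclobutene C8–C15=C14–C9 on the α face, 8β-CH3, side chain on C9β)
Conditions: C2H2 (sat.), hν (Hg lamp, uranium-glass filter, λ > 340 nm), acetone, −78 °C
Reagents that add atoms: none
Why: Enone–alkyne [2+2] photocycloaddition through the triplet enone and a 1,4-biradical: the β-carbon C9 bonds axially, anti to the C10 methyl group with C11 staying equatorial, and closure at C8 can only be cis, which sets C8 and C9 together on the α face. The long-wavelength filter excites the enone but not the β,γ-unsaturated ketone product, which protects it from a 1,3-acyl shift.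

Step 6
Reactants: 8 13,13-ethylenedioxy-13,14-seco-8,15:9,14-dicyclolabd-14-en-7-one
Product: 10 7β-hydroxy-13,14-seco-8,15:9,14-dicyclolabd-14-en-13-one, via hydroxy acetal 9 (not isolated)
Conditions: NaBH4, MeOH/THF, 0 °C to rt; then 2 M HCl (aq.), rt
Reagents that add atoms: water, O
Why: Hydride reduction of the C7 ketone while C13 is masked, then acid hydrolysis of the dioxolane in the same flask. Hydride should come from the α face, anti to the C8 methyl group, to give the 7β-alcohol; dilute acid at rt does not ionise the secondary carbinol or the cyclobutene.

Step 7
Reactants: 10 7β-hydroxy-13,14-seco-8,15:9,14-dicyclolabd-14-en-13-one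
Product: 11 8,15:9,14-dicyclolabdane-7β,13-diol (H-14 cis to C10, 13-OH trans to C15)
Conditions: SmI2 (3 equiv), HMPA (10 equiv), t-BuOH (2 equiv), THF, 0 °C to rt, slow addition of 10
Reagents that add atoms: none
Why: SmI2 made strongly reducing by HMPA transfers one electron to the C13 carbonyl, the only reducible group in 10, and the samarium-bound ketyl adds to C14 of the strained C14=C15 cyclobutene; the cyclobutyl radical at C15 is then reduced by a second equivalent of SmI2 and protonated by t-BuOH. The closest known reaction type is the SmI2–HMPA ketyl–olefin cyclisation of unactivated δ,ε-unsaturated methyl ketones to 2-substituted 1-methylcyclopentanols. Ring D closes in the 5-exo-trig mode; attack at C15 would be 6-endo and would build a bridged bicyclo[2.1.1]hexane, so it should not compete. C14 is set by geometry: the tether reaches the cyclobutene only from the face that carries C11, so C13–C14 forms cis to C9–C11 and H-14 ends up cis to C10. C13 is set in the transition state, where the oxygen with its samarium–HMPA shell lies anti to C15 because of repulsion between the ketyl oxygen and the alkene carbon that becomes the radical; this gives hydroxyl trans and methyl cis to C15. The step needs chemoselectivity (secured by keeping C7 as an alcohol, since a C7 ketyl would open the four-membered ring by C8–C9 cleavage to an allylic radical), regioselectivity (secured by ring strain and the 5-exo preference) and C13 diastereoselectivity (secured by the anti preference).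

Step 8
Reactants: 11 8,15:9,14-dicyclolabdane-7β,13-diol
Product: 12 13-hydroxy-8,15:9,14-dicyclolabdan-7-one
Conditions: Dess–Martin periodinane, NaHCO3, CH2Cl2, rt
Reagents that add atoms: none
Why: Dess–Martin oxidation of the secondary alcohol; the tertiary C13 alcohol cannot be oxidised, and the buffered neutral medium spares the cyclobutane and the tertiary carbinol.

Step 9
Reactants: 12 13-hydroxy-8,15:9,14-dicyclolabdan-7-one
Product: 14 6,13-dihydroxy-8,15:9,14-dicyclolabd-5-en-7-one (diosphenol), via 6α-hydroperoxide 13 (not isolated)
Conditions: KOtBu, O2 (1 atm), t-BuOH/THF, rt; aq. HCl work-up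
Reagents that add atoms: dioxygen, O=O
Why: Enolate autoxidation: C8 is quaternary, so only the C6 enolate forms; it takes up O2 to hydroperoxide 13, which loses water under base to the α-diketone, isolated as its Δ5 enol. The C5 stereocentre is given up on purpose and is reset in step 11.

Step 10
Reactants: 14 6,13-dihydroxy-8,15:9,14-dicyclolabd-5-en-7-one
Product: 15 6-acetoxy-13-hydroxy-8,15:9,14-dicyclolabd-5-en-7-one
Conditions: Ac2O, pyridine, rt
Reagents that add atoms: acetic anhydride, CC(=O)OC(C)=O
Why: O-Acetylation of the acidic enol hydroxyl of a diosphenol; the tertiary C13 alcohol does not react without a nucleophilic catalyst.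

Step 11
Reactants: 15 6-acetoxy-13-hydroxy-8,15:9,14-dicyclolabd-5-en-7-one
Product: 16 6β-acetoxy-13-hydroxy-8,15:9,14-dicyclolabdan-7-one (CNP0330581.1)
Conditions: H2 (40 bar), Pd/C, EtOAc, rt
Reagents that add atoms: none
Why: Heterogeneous catalytic hydrogenation of the enol acetate double bond with syn delivery of both hydrogens from the α face, because the β face is covered by the C4β, C8β and C10β methyl groups. This gives 5α-H (trans ring fusion) and 6α-H, and so the axial 6β-acetate; the neutral medium avoids epimerisation at C6.

## Compound list

1 | (−)-sclareol [(13R)-labd-14-ene-8α,13-diol] | C=C[C@](C)(O)CC[C@@H]1[C@@]2(C)CCCC(C)(C)[C@@H]2CC[C@@]1(C)O | starting material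
2 | labdane-8α,13,14,15-tetraol (both C14 epimers) | OCC(O)[C@](C)(O)CC[C@@H]1[C@@]2(C)CCCC(C)(C)[C@@H]2CC[C@@]1(C)O | intermediate (not isolated)
3 | 8α-hydroxy-14,15-dinorlabdan-13-one | CC(=O)CC[C@@H]1[C@@]2(C)CCCC(C)(C)[C@@H]2CC[C@@]1(C)O | intermediate
4 | 14,15-dinorlabd-8-en-13-one | CC(=O)CCC1=C(C)CC[C@H]2C(C)(C)CCC[C@]12C | intermediate
5 | 13,13-ethylenedioxy-14,15-dinorlabd-8-ene | CC1(OCCO1)CCC2=C(C)CC[C@H]3C(C)(C)CCC[C@]23C | intermediate
6 | 13,13-ethylenedioxy-14,15-dinorlabd-8-en-7-one | CC1(OCCO1)CCC2=C(C)C(=O)C[C@H]3C(C)(C)CCC[C@]23C | intermediate
7 | acetylene | C#C | starting material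
8 | 13,13-ethylenedioxy-13,14-seco-8,15:9,14-dicyclolabd-14-en-7-one | C1C(=O)[C@@]2(C)C=C[C@@]2(CCC3(C)OCCO3)[C@@]2(C)CCCC(C)(C)[C@H]12 | intermediate
9 | 13,13-ethylenedioxy-13,14-seco-8,15:9,14-dicyclolabd-14-en-7β-ol | C1[C@H](O)[C@@]2(C)C=C[C@@]2(CCC3(C)OCCO3)[C@@]2(C)CCCC(C)(C)[C@H]12 | intermediate (not isolated)
10 | 7β-hydroxy-13,14-seco-8,15:9,14-dicyclolabd-14-en-13-one | C1[C@H](O)[C@@]2(C)C=C[C@@]2(CCC(C)=O)[C@@]2(C)CCCC(C)(C)[C@H]12 | intermediate
11 | 8,15:9,14-dicyclolabdane-7β,13-diol | C1[C@H](O)[C@@]2(C)C[C@H]3[C@@]2(CC[C@]3(C)O)[C@@]2(C)CCCC(C)(C)[C@H]12 | intermediate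
12 | 13-hydroxy-8,15:9,14-dicyclolabdan-7-one | C1C(=O)[C@@]2(C)C[C@H]3[C@@]2(CC[C@]3(C)O)[C@@]2(C)CCCC(C)(C)[C@H]12 | intermediate
13 | 6α-hydroperoxy-13-hydroxy-8,15:9,14-dicyclolabdan-7-one | OO[C@H]1C(=O)[C@@]2(C)C[C@H]3[C@@]2(CC[C@]3(C)O)[C@@]2(C)CCCC(C)(C)[C@H]12 | intermediate (not isolated)
14 | 6,13-dihydroxy-8,15:9,14-dicyclolabd-5-en-7-one | OC=1C(=O)[C@@]2(C)C[C@H]3[C@@]2(CC[C@]3(C)O)[C@@]2(C)CCCC(C)(C)C=12 | intermediate
15 | 6-acetoxy-13-hydroxy-8,15:9,14-dicyclolabd-5-en-7-one | CC(=O)OC=1C(=O)[C@@]2(C)C[C@H]3[C@@]2(CC[C@]3(C)O)[C@@]2(C)CCCC(C)(C)C=12 | intermediate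
16 | 6β-acetoxy-13-hydroxy-8,15:9,14-dicyclolabdan-7-one (CNP0330581.1) | CC(=O)O[C@@H]1C(=O)[C@@]2(C)C[C@H]3[C@@]2(CC[C@]3(C)O)[C@@]2(C)CCCC(C)(C)[C@H]12 | target

## Step count and least certain steps

Total step count: 11 steps. Longest linear sequence: 11 steps (1 to 16; 7 is a purchased gas).

**Step 7 (key step).** The most likely problem is erosion of diastereocontrol at C13. The rigid spiro-type junction at C9 distorts the chair-like transition state, and the large samarium–HMPA alkoxide may follow sterics instead of the electronic anti preference. The fallback separates the C13 configuration from the ring closure. It sets out from 11 obtained in admixture with its C13 epimer, 13-epi-8,15:9,14-dicyclolabdane-7β,13-diol F1. The mixture is oxidised under the conditions of step 8 to 12 and 13-epi-13-hydroxy-8,15:9,14-dicyclolabdan-7-one F2. The whole mixture is dehydrated with the Burgess reagent (toluene, 60 °C) to 8,15:9,14-dicyclolabd-13(16)-en-7-one F3 and its double-bond isomer 8,15:9,14-dicyclolabd-12-en-7-one F4. Mukaiyama hydration of both alkenes (Co(acac)2, PhSiH3, O2, i-PrOH) goes through the same tertiary C13 radical, which should take up oxygen from the exo face of the bicyclo[3.2.0]heptane (the face of H-14, away from C15). The fallback comes back to the route at 12.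

**Step 11.** The most likely problems are slow hydrogen uptake at the tetrasubstituted alkene, whose C5 lies between two quaternary carbons, and incomplete face selection, since the α face carries the cyclobutane. The fallback sets out from 14 and replaces hydrogenation by hydride delivery and ester transfer. NaBH4 in MeOH reduces C7, the resulting enol ketonises to the trans-fused 6-ketone, and this is reduced from the α face to 8,15:9,14-dicyclolabdane-6β,7β,13-triol F5. MeC(OMe)3 with PPTS converts the cis-6,7-diol into the cyclic orthoacetate F6. Dilute aqueous AcOH opens F6 to the axial ester, 6β-acetoxy-8,15:9,14-dicyclolabdane-7β,13-diol F7. Dess–Martin oxidation of the remaining secondary alcohol comes back to the route at 16.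

**Step 5.** The most likely problems are sluggish addition of the poorly soluble gas to a tetrasubstituted enone and secondary photoreaction (1,3-acyl shift) of the β,γ-unsaturated ketone product on prolonged irradiation. The fallback sets out from 6 and uses a liquid acetylene surrogate. Irradiation in the presence of excess (Z)-1,2-dichloroethene gives the saturated adduct 14,15-dichloro-13,13-ethylenedioxy-13,14-seco-8,15:9,14-dicyclolabdan-7-one F8, as chloride epimers on the α-fused cyclobutane. NaBH4 reduces it to the 7β-alcohol 14,15-dichloro-13,13-ethylenedioxy-13,14-seco-8,15:9,14-dicyclolabdan-7β-ol F9. Reductive 1,2-elimination with sodium naphthalenide (THF, −78 °C) forms the cyclobutene and comes back to the route at 9, which is hydrolysed as in the second stage of step 6.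

**Step 4.** The most likely problem is competing oxidation at C11 or C17, or over-oxidation, because three allylic positions flank the tetrasubstituted alkene. The fallback fixes the position of the oxygen by construction and also bypasses the regiochemistry of step 2. It sets out from 3.
- SOCl2 in pyridine at −78 °C eliminates through the chlorosulfite toward the methyl group and gives 14,15-dinorlabd-8(17)-en-13-one F10.
- SeO2 (cat.) with t-BuOOH hydroxylates the ring allylic position to 7α-hydroxy-14,15-dinorlabd-8(17)-en-13-one F11.
- Dess–Martin oxidation gives 14,15-dinorlabd-8(17)-ene-7,13-dione F12.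
- RhCl3·3H2O in hot EtOH moves the exocyclic double bond into conjugation in the ring to give 14,15-dinorlabd-8-ene-7,13-dione F13.
- Selective dioxolane formation at the saturated C13 ketone (HOCH2CH2OH, PPTS) comes back to the route at 6.

## Further compounds

F1 | step 7 | 13-epi-8,15:9,14-dicyclolabdane-7β,13-diol | C1[C@H](O)[C@@]2(C)C[C@H]3[C@@]2(CC[C@@]3(C)O)[C@@]2(C)CCCC(C)(C)[C@H]12
F2 | step 7 | 13-epi-13-hydroxy-8,15:9,14-dicyclolabdan-7-one | C1C(=O)[C@@]2(C)C[C@H]3[C@@]2(CC[C@@]3(C)O)[C@@]2(C)CCCC(C)(C)[C@H]12
F3 | step 7 | 8,15:9,14-dicyclolabd-13(16)-en-7-one | C1C(=O)[C@@]2(C)C[C@H]3[C@@]2(CCC3=C)[C@@]2(C)CCCC(C)(C)[C@H]12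
F4 | step 7 | 8,15:9,14-dicyclolabd-12-en-7-one | C1C(=O)[C@@]2(C)C[C@H]3[C@@]2(CC=C3C)[C@@]2(C)CCCC(C)(C)[C@H]12
F5 | step 11 | 8,15:9,14-dicyclolabdane-6β,7β,13-triol | O[C@@H]1[C@H](O)[C@@]2(C)C[C@H]3[C@@]2(CC[C@]3(C)O)[C@@]2(C)CCCC(C)(C)[C@H]12
F6 | step 11 | 6β,7β-O-(1-methoxyethylidene)-8,15:9,14-dicyclolabdane-6β,7β,13-triol (both orthoester epimers) | COC4(C)O[C@@H]1[C@H](O4)[C@@]2(C)C[C@H]3[C@@]2(CC[C@]3(C)O)[C@@]2(C)CCCC(C)(C)[C@H]12
F7 | step 11 | 6β-acetoxy-8,15:9,14-dicyclolabdane-7β,13-diol | CC(=O)O[C@@H]1[C@H](O)[C@@]2(C)C[C@H]3[C@@]2(CC[C@]3(C)O)[C@@]2(C)CCCC(C)(C)[C@H]12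
F8 | step 5 | 14,15-dichloro-13,13-ethylenedioxy-13,14-seco-8,15:9,14-dicyclolabdan-7-one (chloride epimers) | C1C(=O)[C@@]2(C)C(Cl)C(Cl)[C@@]2(CCC3(C)OCCO3)[C@@]2(C)CCCC(C)(C)[C@H]12
F9 | step 5 | 14,15-dichloro-13,13-ethylenedioxy-13,14-seco-8,15:9,14-dicyclolabdan-7β-ol (chloride epimers) | C1[C@H](O)[C@@]2(C)C(Cl)C(Cl)[C@@]2(CCC3(C)OCCO3)[C@@]2(C)CCCC(C)(C)[C@H]12
F10 | step 4 | 14,15-dinorlabd-8(17)-en-13-one | CC(=O)CC[C@@H]1[C@@]2(C)CCCC(C)(C)[C@@H]2CCC1=C
F11 | step 4 | 7α-hydroxy-14,15-dinorlabd-8(17)-en-13-one | CC(=O)CC[C@@H]1[C@@]2(C)CCCC(C)(C)[C@@H]2C[C@@H](O)C1=C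
F12 | step 4 | 14,15-dinorlabd-8(17)-ene-7,13-dione | CC(=O)CC[C@@H]1[C@@]2(C)CCCC(C)(C)[C@@H]2CC(=O)C1=C
F13 | step 4 | 14,15-dinorlabd-8-ene-7,13-dione | CC(=O)CCC1=C(C)C(=O)C[C@H]2C(C)(C)CCC[C@]12C
A1 | alternative 1 | 7α-(tert-butyldimethylsilyloxy)-13,13-ethylenedioxy-13,14-seco-8,15:9,14-dicyclolabd-5-en-15-one | C=1[C@@H](O[Si](C)(C)C(C)(C)C)[C@@]2(C)C(=O)C[C@@]2(CCC3(C)OCCO3)[C@@]2(C)CCCC(C)(C)C=12
A2 | alternative 1 | (E)-tert-butyldimethyl[2-(2,6,6-trimethylcyclohex-1-en-1-yl)ethenyloxy]silane | CC1=C(/C=C/O[Si](C)(C)C(C)(C)C)C(C)(C)CCC1
A3 | alternative 1 | 2-methyl-3-[2-(2-methyl-1,3-dioxolan-2-yl)ethyl]cyclobut-2-en-1-one | CC1=C(CCC2(C)OCCO2)CC1=O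
A4 | alternative 2 | 15-(methoxycarbonyl)-13-(triethylsilyloxy)-8,15:9,14-dicyclolabdan-7-one | C1C(=O)[C@@]2(C)[C@@H](C(=O)OC)[C@H]3[C@@]2(CC[C@]3(C)O[Si](CC)(CC)CC)[C@@]2(C)CCCC(C)(C)[C@H]12
A5 | alternative 2 | ring-expanded α-diazo ketone (carbonyl between C8 and C15, diazo on C15, 7-ketone, 13-triethylsilyl ether) | C1C(=O)[C@@]2(C)C(=O)C(=[N+]=[N-])[C@H]3[C@@]2(CC[C@]3(C)O[Si](CC)(CC)CC)[C@@]2(C)CCCC(C)(C)[C@H]12
A6 | alternative 3 | 16-nor-8,15:9,14-dicyclolabdane-7,13-dione | C1C(=O)[C@@]2(C)C[C@H]3[C@@]2(CCC3=O)[C@@]2(C)CCCC(C)(C)[C@H]12
A7 | alternative 3 | 6-[(3E)-4,8-dimethylnona-3,8-dienoyl]-6-methylbicyclo[3.2.0]hept-1(5)-en-2-one | C=C(C)CCC/C(C)=C/CC(=O)[C@@]1(C)CC2=C1CCC2=O
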